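The cyclohexane ring (C5–C10, elemane numbering) is read as the endo adduct of a 2-pyrone. The carbon substituent on C5 and the oxygen on C8 are cis across the ring, while the C6 oxygen and the C7 side chain share the opposite face; a C5–C4(=O)–O–C8 lactone bridge with an endo (Z)-dienophile encodes exactly this pattern. A copper–bisoxazoline-catalysed inverse-electron-demand Diels–Alder reaction of allyl 4-methyl-2-oxo-2H-pyran-3-carboxylate with a (Z)-silyl enol ether forms C5–C6 and C7–C8 and sets four stereocentres in one operation. The rigid bicyclic lactone then directs a radical alkynylation that creates the quaternary C10 and is finally opened to release the C8 hydroxyl.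

Key step: step 6

Remark on numbering: C10 is the quaternary carbon (CH3 = C14, vinyl = C1=C2), C9 the CH2, C8 the O-acyl carbon, C7 bears C11(=C13H2)–C12O2H, C6 bears OH, C5 bears C4(=C15H2)–C3H2OH; primed numbers belong to the C8 acyl group. For the bicyclic intermediates, "endo" means syn to the C7=C8 bridge of the 2-oxabicyclo[2.2.2]octene, i.e. anti to the lactone bridge.
The enantiomer of the C2-symmetric bisoxazoline complex of Cu(OTf)2 that delivers the cycloadduct drawn in the compound list is used in step 6.

Step 1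
Reactants: 1 diallyl malonate; 2 acetone
Product: 3 diallyl 2-(propan-2-ylidene)malonate
Conditions: Ac2O, ZnCl2 (cat.), reflux
Reagents that add atoms: none
Why: Knoevenagel condensation of the malonate with acetone, with Ac2O consuming the water formed, should give the tetrasubstituted alkylidene malonate and creates no stereocentre.

Step 2
Reactants: 3 diallyl 2-(propan-2-ylidene)malonate
Product: 4 diallyl 2-[(3E)-4-(dimethylamino)but-3-en-2-ylidene]malonate
Conditions: Me2NCH(OMe)2, toluene, 110 °C
Reagents that add atoms: N,N-dimethylformamide dimethyl acetal, COC(OC)N(C)C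
Why: The γ-methyl groups of the alkylidene malonate are vinylogously acidic and condense with the formamide acetal (aminomethylenation to an enamine) to give the push–pull dienamine, the trans enamine being the stable isomer.

Step 3
Reactants: 4 diallyl 2-[(3E)-4-(dimethylamino)but-3-en-2-ylidene]malonate
Product: 5 allyl 4-methyl-2-oxo-2H-pyran-3-carboxylate
Conditions: HCO2H/H2O (88 %), 90 °C
Reagents that add atoms: water, O
Why: Acid hydrolysis of the enamine unmasks the δ-enol, which lactonises onto the cis ester with loss of allyl alcohol; this acid-mediated cyclisation of (3-aminoallylidene)malonates is an established 2-pyrone synthesis driven by the aromatic stabilisation of the pyrone.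

Step 4
Reactants: 6 (tert-butyldimethylsilyloxy)acetaldehyde; 7 tert-butyl (triphenylphosphoranylidene)acetate
Product: 8 tert-butyl (2E)-4-(tert-butyldimethylsilyloxy)but-2-enoate
Conditions: CH2Cl2, rt
Reagents that add atoms: none
Why: Wittig olefination with a stabilised ylide should give the (E)-enoate with high selectivity.

Step 5
Reactants: 8 tert-butyl (2E)-4-(tert-butyldimethylsilyloxy)but-2-enoate
Product: 10 tert-butyl (3Z)-4-(tert-butyldimethylsilyloxy)but-3-enoate, via lithium dienolate 9 (not isolated)
Conditions: LiN(i-Pr)2, DMPU, THF, −78 °C; then AcOH, −78 °C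
Reagents that add atoms: none
Why: γ-Deprotonation gives the 1-silyloxy dienolate, in which the oxygen substituent prefers the cisoid position (syn effect), so kinetic α-protonation (deconjugative protonation of an extended enolate) should give the (Z)-enol ether.

Step 6
Reactants: 5 allyl 4-methyl-2-oxo-2H-pyran-3-carboxylate; 10 tert-butyl (3Z)-4-(tert-butyldimethylsilyloxy)but-3-enoate
Product: 11 allyl 6-endo-(2-tert-butoxy-2-oxoethyl)-5-endo-(tert-butyldimethylsilyloxy)-8-methyl-3-oxo-2-oxabicyclo[2.2.2]oct-7-ene-4-carboxylate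
Conditions: Cu(OTf)2 (10 mol %), 2,2′-(propane-2,2-diyl)bis(4-tert-butyl-4,5-dihydrooxazole) (11 mol %; the antipode that leads to 11 as drawn), 4 Å molecular sieves, CH2Cl2, −20 → 0 °C
Reagents that add atoms: none
Why: The Cu(OTf)2–bisoxazoline complex chelates the 2-oxo and 3-ester carbonyls of 5, the nucleophilic β-carbon of the (Z)-silyl enol ether 10 attacks the electrophilic pyrone C6 (C8–C7 bond of the target) and the enol-ether α-carbon bonds to pyrone C3 (C5–C6 bond), either as a strongly asynchronous [4+2] cycloaddition or as a fast vinylogous Mukaiyama–Michael addition followed by ring closure; the closest known reaction type is the copper–bisoxazoline-catalysed inverse-electron-demand Diels–Alder reaction of 3-carboalkoxy-2-pyrones with enol ethers. The six-membered carbocycle closes across the diene termini as the second bond of the [4+2] process (a 6-(enolexo)-exo-trig closure if stepwise), leaving the lactone as the C4(=O)–O bridge of a 2-oxabicyclo[2.2.2]octene. C5 and C8 are held cis by the bridge itself, C6 and C7 become mutually cis because the (Z)-geometry of 10 is transferred suprafacially, and both lie anti to the lactone bridge because the silyloxy group takes the endo orientation. The absolute configuration is set by the ligand, which shields one face of the chelated pyrone. The step needs the regiochemistry "oxygen-bearing carbon to pyrone C3", which follows from the polarisation of both partners, and ring closure faster than bond rotation in any zwitterion, which the chelated cisoid dienolate and the low temperature should secure.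

Step 7
Reactants: 11 bridged lactone allyl ester
Product: 12 6-endo-(2-tert-butoxy-2-oxoethyl)-5-endo-(tert-butyldimethylsilyloxy)-8-methyl-3-oxo-2-oxabicyclo[2.2.2]oct-7-ene-4-carboxylic acid
Conditions: Pd(PPh3)4 (5 mol %), N-methylaniline, THF, rt
Reagents that add atoms: none
Why: Tsuji–Trost deallylation by zerovalent palladium should cleave the unhindered allyl ester much faster than the bridged allylic lactone, whose ionisation would require the metal on the alkene face shielded by the endo substituents, and the weakly nucleophilic aniline traps the allyl group without opening the lactone.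

Step 8
Reactants: 12 bridgehead carboxylic acid
Product: 14 tert-butyl 2-[5-endo-(tert-butyldimethylsilyloxy)-8-methyl-3-oxo-2-oxabicyclo[2.2.2]oct-7-en-6-endo-yl]acetate, via Barton ester 13 (not isolated)
Conditions: 1-hydroxypyridine-2(1H)-thione, DCC, DMAP (cat.), CH2Cl2, 0 °C → rt, dark; then t-BuSH, hν (tungsten lamp), PhH, rt
Reagents that add atoms: none
Why: Barton reductive decarboxylation generates a bridgehead radical that can neither invert nor delocalise into the adjacent alkene, so hydrogen transfer from the thiol replaces the carboxyl group with retention and leaves H5 anti to the lactone bridge.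

Step 9
Reactants: 14 bridged lactone alkene
Product: 15 tert-butyl 2-[5-(tert-butyldimethylsilyloxy)-8-methyl-3-oxo-8-(trimethylsilylethynyl)-2-oxabicyclo[2.2.2]octan-6-yl]acetate (alkynyl group syn to the lactone bridge)
Conditions: Fe(acac)3 (30 mol %), PhSiH3, alkynyl sulfone, EtOH/THF, 50 °C
Reagents that add atoms: trimethyl{[(4-methylphenyl)sulfonyl]ethynyl}silane, Cc1ccc(cc1)S(=O)(=O)C#C[Si](C)(C)C
Why: Mukaiyama-type hydrogen-atom transfer from an iron hydride to the trisubstituted alkene places H on C9 and a tertiary radical on C10, which adds to the alkynyl sulfone and expels the sulfonyl radical (radical hydroalkynylation); attack should occur on the face syn to the flat lactone bridge because the other face is covered by the endo C6 silyloxy group, which sets the quaternary C10 with the two-carbon unit cis to C4 and O8.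

Step 10
Reactants: 15 silylalkyne
Product: 16 tert-butyl 2-[5-(tert-butyldimethylsilyloxy)-8-ethynyl-8-methyl-3-oxo-2-oxabicyclo[2.2.2]octan-6-yl]acetate
Conditions: Bu4NF, AcOH, THF, −20 °C
Reagents that add atoms: none
Why: Fluoride-induced protodesilylation of the alkynylsilane is far faster than cleavage of the hindered secondary silyl ether, and the AcOH buffer keeps the lactone and the ester intact.

Step 11
Reactants: 16 terminal alkyne
Product: 17 tert-butyl 2-[5-(tert-butyldimethylsilyloxy)-8-ethenyl-8-methyl-3-oxo-2-oxabicyclo[2.2.2]octan-6-yl]acetate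
Conditions: H2 (1 atm), Pd/CaCO3 poisoned with Pb(OAc)2, quinoline, EtOAc, rt
Reagents that add atoms: none
Why: Lindlar semihydrogenation should stop cleanly at the vinyl group, since the alkyne is the only reducible π-bond.

Step 12
Reactants: 17 vinyl lactone
Product: 19 tert-butyl 2-[2-(tert-butyldimethylsilyloxy)-4-ethenyl-6-hydroxy-3-(methoxymethoxyacetyl)-4-methylcyclohexyl]acetate, via lithium hemiketalate 18 (not isolated)
Conditions: Bu3SnCH2OCH2OMe, n-BuLi, THF, −78 °C; then 17, −78 °C; aq. NH4Cl
Reagents that add atoms: tributyl[(methoxymethoxy)methyl]stannane, CCCC[Sn](CCCC)(CCCC)COCOC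
Why: Tin–lithium exchange gives the α-alkoxy organolithium, which should add to the strained bridged lactone carbonyl faster than to the tert-butyl ester; the bridged lithium hemiketalate resists a second addition at −78 °C and opens on work-up to the ketone and the free C8 hydroxyl, C5 keeping its configuration, which is also the thermodynamically preferred one.

Step 13
Reactants: 19 hydroxy ketone
Product: 20 tert-butyl 2-{2-(tert-butyldimethylsilyloxy)-4-ethenyl-6-hydroxy-3-[3-(methoxymethoxy)prop-1-en-2-yl]-4-methylcyclohexyl}acetate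
Conditions: Zn, CH2Br2, TiCl4, THF/CH2Cl2, 0 °C → rt
Reagents that add atoms: dibromomethane, BrCBr
Why: Takai–Lombardo methylenation is non-basic and chemoselective for ketones over esters, so neither the α-stereocentre C5 nor the β-silyloxy group is endangered.

Step 14
Reactants: 20 hydroxy ester
Product: 23 tert-butyl 2-{2-(tert-butyldimethylsilyloxy)-4-ethenyl-6-hydroxy-3-[3-(methoxymethoxy)prop-1-en-2-yl]-4-methylcyclohexyl}prop-2-enoate, via Mannich base 21 (not isolated), via trimethylammonium iodide 22 (not isolated)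
Conditions: LiN(i-Pr)2 (3 equiv), THF, −78 °C; CH2=NMe2+ I−, −78 → 0 °C; then MeI, MeOH, rt; then DBU, CH2Cl2, rt
Reagents that add atoms: N,N-dimethylmethaniminium iodide (Eschenmoser's salt), C=[N+](C)C.[I-]
Why: Aminomethylation of the ester enolate with Eschenmoser's salt (Mannich reaction), N-methylation and base-induced elimination of trimethylamine is a standard α-methylenation sequence; the C8 alkoxide is a spectator because the bulky tert-butyl ester and the trans arrangement at C7/C8 disfavour lactonisation.

Step 15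
Reactants: 24 (4R)-4-hydroxyoxolan-2-one
Product: 27 (4R)-4-hydroxy-3-methylideneoxolan-2-one, via aminomethyl lactone 25 (not isolated), via ammonium iodide 26 (not isolated)
Conditions: LiN(i-Pr)2 (2.2 equiv), THF, −78 °C; CH2=NMe2+ I−, −78 → 0 °C; then MeI, MeOH, rt; then aq. NaHCO3, CH2Cl2, rt
Reagents that add atoms: N,N-dimethylmethaniminium iodide (Eschenmoser's salt), C=[N+](C)C.[I-]
Why: The alkoxide–enolate dianion of the β-hydroxy lactone cannot β-eliminate and is aminomethylated at C3 (Mannich reaction), and quaternisation–elimination then gives the α-methylene lactone with the chiral-pool carbinol centre untouched.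

Step 16
Reactants: 27 (4R)-4-hydroxy-3-methylideneoxolan-2-one
Product: 30 (3R)-3,4-bis(tert-butyldimethylsilyloxy)-2-methylidenebutanoic acid, via lithium carboxylate 28 (not isolated), via silyl ester 29 (not isolated)
Conditions: LiOH, THF/H2O, 0 °C; concentrate; t-BuMe2SiOTf, 2,6-lutidine, CH2Cl2, 0 °C → rt; then K2CO3 (cat.), MeOH, 0 °C; pH 4 buffer
Reagents that add atoms: lithium hydroxide, [Li+].[OH-]; tert-butyldimethylsilyl trifluoromethanesulfonate, CC(C)(C)[Si](C)(C)OS(=O)(=O)C(F)(F)F
Why: Saponification opens the lactone, exhaustive silylation traps the seco acid before it can relactonise, and the labile silyl ester alone is then cleaved by methanolysis to leave the acid with both hydroxyls silylated.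

Step 17
Reactants: 23 C8 alcohol; 30 (3R)-3,4-bis(tert-butyldimethylsilyloxy)-2-methylidenebutanoic acid
Product: 32 fully protected C8 ester (O6, O3′ and O4′ silylated; O3 as methoxymethyl ether; C12 as tert-butyl ester), via mixed anhydride 31 (not isolated)
Conditions: 2,4,6-trichlorobenzoyl chloride, Et3N, THF, rt; then 23, DMAP, toluene, rt → 40 °C
Reagents that add atoms: none
Why: Yamaguchi esterification through the mixed anhydride and DMAP is suited to hindered secondary alcohols, O8 is the only free hydroxyl, and the acid has no epimerisable centre α to the carbonyl.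

Step 18
Reactants: 32 fully protected C8 ester
Product: 34 C12 carboxylic acid with free C3 hydroxyl and three silyl ethers (O6, O3′, O4′), via pyridinium silyl ester 33 (not isolated)
Conditions: Me3SiOTf, 2,2′-bipyridyl, CH2Cl2, 0 °C → rt; then H2O, rt
Reagents that add atoms: none
Why: Me3SiOTf buffered by 2,2′-bipyridyl should convert the methoxymethyl ether into a water-labile pyridinium acetal and the tert-butyl ester into a silyl ester with loss of isobutene (silyl-triflate-mediated acetal and tert-butyl ester cleavage), both being released by water while the three silyl ethers survive, so that the acid is freed while O6 is still blocked and cannot lactonise.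

Step 19
Reactants: 34 tris-silyl ether acid
Product: 35 2-[(1S,2S,3S,4S,6S)-6-{[(3R)-3,4-dihydroxy-2-methylidenebutanoyl]oxy}-4-ethenyl-2-hydroxy-3-(3-hydroxyprop-1-en-2-yl)-4-methylcyclohexyl]prop-2-enoic acid (target)
Conditions: HF·pyridine, pyridine, THF, 0 °C → rt; pH 5 buffer, 0 °C
Reagents that add atoms: none
Why: Pyridine-buffered HF·pyridine (fluoride desilylation) removes the three silyl ethers under mildly acidic conditions that avoid base-induced self-lactonisation of the dihydroxyacyl group, and a cold buffered work-up limits acid-catalysed closure of the C6 hydroxyl onto the C12 acid.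

Compound list
1 | diallyl malonate | C=CCOC(=O)CC(=O)OCC=C | starting material
2 | acetone | CC(C)=O | starting material
3 | diallyl 2-(propan-2-ylidene)malonate | CC(C)=C(C(=O)OCC=C)C(=O)OCC=C | intermediate
4 | diallyl 2-[(3E)-4-(dimethylamino)but-3-en-2-ylidene]malonate | CN(C)/C=C/C(C)=C(C(=O)OCC=C)C(=O)OCC=C | intermediate
5 | allyl 4-methyl-2-oxo-2H-pyran-3-carboxylate | CC1=C(C(=O)OCC=C)C(=O)OC=C1 | intermediate
6 | (tert-butyldimethylsilyloxy)acetaldehyde | CC(C)(C)[Si](C)(C)OCC=O | starting material
7 | tert-butyl (triphenylphosphoranylidene)acetate | CC(C)(C)OC(=O)C=P(c1ccccc1)(c1ccccc1)c1ccccc1 | starting material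
8 | tert-butyl (2E)-4-(tert-butyldimethylsilyloxy)but-2-enoate | CC(C)(C)OC(=O)/C=C/CO[Si](C)(C)C(C)(C)C | intermediate
9 | lithium dienolate of 8 with (Z)-silyloxyvinyl unit | [Li+].[O-]C(OC(C)(C)C)=C/C=C\O[Si](C)(C)C(C)(C)C | intermediate
10 | tert-butyl (3Z)-4-(tert-butyldimethylsilyloxy)but-3-enoate | CC(C)(C)OC(=O)C/C=C\O[Si](C)(C)C(C)(C)C | intermediate
11 | allyl 6-endo-(2-tert-butoxy-2-oxoethyl)-5-endo-(tert-butyldimethylsilyloxy)-8-methyl-3-oxo-2-oxabicyclo[2.2.2]oct-7-ene-4-carboxylate (5- and 6-substituents cis; absolute configuration as in the SMILES) | CC1=C[C@@H]2OC(=O)[C@@]1(C(=O)OCC=C)[C@H](O[Si](C)(C)C(C)(C)C)[C@@H]2CC(=O)OC(C)(C)C | intermediate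
12 | 4-carboxylic acid corresponding to 11 | CC1=C[C@@H]2OC(=O)[C@@]1(C(=O)O)[C@H](O[Si](C)(C)C(C)(C)C)[C@@H]2CC(=O)OC(C)(C)C | intermediate
13 | 2-thioxopyridin-1(2H)-yl ester of 12 (Barton ester) | CC1=C[C@@H]2OC(=O)[C@@]1(C(=O)On3ccccc3=S)[C@H](O[Si](C)(C)C(C)(C)C)[C@@H]2CC(=O)OC(C)(C)C | intermediate
14 | tert-butyl 2-[5-endo-(tert-butyldimethylsilyloxy)-8-methyl-3-oxo-2-oxabicyclo[2.2.2]oct-7-en-6-endo-yl]acetate (bridgehead H4 in place of the carboxyl group) | CC1=C[C@@H]2OC(=O)[C@H]1[C@H](O[Si](C)(C)C(C)(C)C)[C@@H]2CC(=O)OC(C)(C)C | intermediate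
15 | tert-butyl 2-[5-(tert-butyldimethylsilyloxy)-8-methyl-3-oxo-8-(trimethylsilylethynyl)-2-oxabicyclo[2.2.2]octan-6-yl]acetate (alkynyl syn to the lactone bridge, methyl on the side of the silyloxy group) | C[C@@]1(C#C[Si](C)(C)C)C[C@@H]2OC(=O)[C@H]1[C@H](O[Si](C)(C)C(C)(C)C)[C@@H]2CC(=O)OC(C)(C)C | intermediate
16 | 8-ethynyl analogue of 15 | C[C@@]1(C#C)C[C@@H]2OC(=O)[C@H]1[C@H](O[Si](C)(C)C(C)(C)C)[C@@H]2CC(=O)OC(C)(C)C | intermediate
17 | 8-ethenyl analogue of 15 | C=C[C@]1(C)C[C@@H]2OC(=O)[C@H]1[C@H](O[Si](C)(C)C(C)(C)C)[C@@H]2CC(=O)OC(C)(C)C | intermediate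
18 | lithium hemiketalate from addition of the (methoxymethoxy)methyl group to the lactone carbonyl of 17 | C=C[C@]1(C)C[C@@H]2OC([O-])(COCOC)[C@H]1[C@H](O[Si](C)(C)C(C)(C)C)[C@@H]2CC(=O)OC(C)(C)C.[Li+] | intermediate
19 | tert-butyl 2-[2-(tert-butyldimethylsilyloxy)-4-ethenyl-6-hydroxy-3-(methoxymethoxyacetyl)-4-methylcyclohexyl]acetate (ring configuration of the target) | C=C[C@]1(C)C[C@H](O)[C@@H](CC(=O)OC(C)(C)C)[C@@H](O[Si](C)(C)C(C)(C)C)[C@@H]1C(=O)COCOC | intermediate
20 | tert-butyl 2-{2-(tert-butyldimethylsilyloxy)-4-ethenyl-6-hydroxy-3-[3-(methoxymethoxy)prop-1-en-2-yl]-4-methylcyclohexyl}acetate | C=C[C@]1(C)C[C@H](O)[C@@H](CC(=O)OC(C)(C)C)[C@@H](O[Si](C)(C)C(C)(C)C)[C@@H]1C(=C)COCOC | intermediate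
21 | α-(dimethylaminomethyl) ester from 20 (Mannich base, C11 unassigned) | C=C[C@]1(C)C[C@H](O)[C@@H](C(CN(C)C)C(=O)OC(C)(C)C)[C@@H](O[Si](C)(C)C(C)(C)C)[C@@H]1C(=C)COCOC | intermediate
22 | trimethylammonium iodide from 21 | C=C[C@]1(C)C[C@H](O)[C@@H](C(C[N+](C)(C)C)C(=O)OC(C)(C)C)[C@@H](O[Si](C)(C)C(C)(C)C)[C@@H]1C(=C)COCOC.[I-] | intermediate
23 | tert-butyl 2-{2-(tert-butyldimethylsilyloxy)-4-ethenyl-6-hydroxy-3-[3-(methoxymethoxy)prop-1-en-2-yl]-4-methylcyclohexyl}prop-2-enoate | C=C[C@]1(C)C[C@H](O)[C@@H](C(=C)C(=O)OC(C)(C)C)[C@@H](O[Si](C)(C)C(C)(C)C)[C@@H]1C(=C)COCOC | intermediate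
24 | (4R)-4-hydroxyoxolan-2-one [(R)-3-hydroxy-γ-butyrolactone] | O=C1C[C@@H](O)CO1 | starting material
25 | (4R)-3-[(dimethylamino)methyl]-4-hydroxyoxolan-2-one (C3 unassigned) | CN(C)CC1[C@@H](O)COC1=O | intermediate
26 | trimethylammonium iodide from 25 | C[N+](C)(C)CC1[C@@H](O)COC1=O.[I-] | intermediate
27 | (4R)-4-hydroxy-3-methylideneoxolan-2-one | C=C1[C@@H](O)COC1=O | intermediate
28 | lithium (3R)-3,4-dihydroxy-2-methylidenebutanoate | [Li+].[O-]C(=O)C(=C)[C@@H](O)CO | intermediate
29 | tert-butyldimethylsilyl (3R)-3,4-bis(tert-butyldimethylsilyloxy)-2-methylidenebutanoate | C=C(C(=O)O[Si](C)(C)C(C)(C)C)[C@@H](O[Si](C)(C)C(C)(C)C)CO[Si](C)(C)C(C)(C)C | intermediate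
30 | (3R)-3,4-bis(tert-butyldimethylsilyloxy)-2-methylidenebutanoic acid | C=C(C(=O)O)[C@@H](O[Si](C)(C)C(C)(C)C)CO[Si](C)(C)C(C)(C)C | intermediate
31 | mixed anhydride of 30 with 2,4,6-trichlorobenzoic acid | C=C(C(=O)OC(=O)c1c(Cl)cc(Cl)cc1Cl)[C@@H](O[Si](C)(C)C(C)(C)C)CO[Si](C)(C)C(C)(C)C | intermediate
32 | fully protected ester: 23 acylated at O8 by 30 | C=C[C@]1(C)C[C@H](OC(=O)C(=C)[C@@H](O[Si](C)(C)C(C)(C)C)CO[Si](C)(C)C(C)(C)C)[C@@H](C(=C)C(=O)OC(C)(C)C)[C@@H](O[Si](C)(C)C(C)(C)C)[C@@H]1C(=C)COCOC | intermediate
33 | trimethylsilyl ester of 34 carrying a 1-(alkoxymethyl)-2,2′-bipyridin-1-ium triflate at O3 | C=C[C@]1(C)C[C@H](OC(=O)C(=C)[C@@H](O[Si](C)(C)C(C)(C)C)CO[Si](C)(C)C(C)(C)C)[C@@H](C(=C)C(=O)O[Si](C)(C)C)[C@@H](O[Si](C)(C)C(C)(C)C)[C@@H]1C(=C)COC[n+]2ccccc2-c2ccccn2.[O-]S(=O)(=O)C(F)(F)F | intermediate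
34 | C12 acid with free C3–OH and silyl ethers at O6, O3′ and O4′ | C=C[C@]1(C)C[C@H](OC(=O)C(=C)[C@@H](O[Si](C)(C)C(C)(C)C)CO[Si](C)(C)C(C)(C)C)[C@@H](C(=C)C(=O)O)[C@@H](O[Si](C)(C)C(C)(C)C)[C@@H]1C(=C)CO | intermediate
35 | 2-[(1S,2S,3S,4S,6S)-6-{[(3R)-3,4-dihydroxy-2-methylidenebutanoyl]oxy}-4-ethenyl-2-hydroxy-3-(3-hydroxyprop-1-en-2-yl)-4-methylcyclohexyl]prop-2-enoic acid (CNP0348657.4) | C=C[C@]1(C)C[C@H](OC(=O)C(=C)[C@@H](O)CO)[C@@H](C(=C)C(=O)O)[C@@H](O)[C@@H]1C(=C)CO | target

Total step count: 19 steps.
Longest linear sequence: 15 steps (steps 1–3, 6–14 and 17–19); the dienophile (steps 4–5) and the side-chain acid (steps 15–16) are made in separate branches.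

Steps most likely to fail

Step 6. The 1,2-disubstituted silyl enol ether may add sluggishly to the 4-methylpyrone, the silyl group may migrate in a long-lived zwitterion, and bond rotation before ring closure would erode the cis relationship at C6/C7 or the facial selectivity. The fallback replaces the silyl enol ether by an alkyl (Z)-enol ether that cannot transfer a silyl group, and exchanges the protecting group afterwards. It sets out from 5 (and from 7 for the new dienophile). Wittig reaction of 7 with commercial (4-methoxybenzyloxy)acetaldehyde should give tert-butyl (2E)-4-[(4-methoxybenzyl)oxy]but-2-enoate F1. Deconjugative protonation as in step 5 should give tert-butyl (3Z)-4-[(4-methoxybenzyl)oxy]but-3-enoate F2. The same Cu(OTf)2–bisoxazoline cycloaddition with 5 should give the 5-endo-(4-methoxybenzyloxy) bridged lactone F3. DDQ in CH2Cl2/pH 7 buffer frees the 5-endo alcohol F4, and t-BuMe2SiOTf/2,6-lutidine brings the route back to 11.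

Step 9. The hindered tertiary C10 radical may be captured too slowly by the alkynyl sulfone, so that premature reduction to the saturated hydrocarbon or loss of face selectivity takes over. The fallback sets out from 14 and uses the same iron-hydride initiation (Fe(acac)3, PhSiH3) but the more reactive acceptor (E)-1,2-bis(phenylsulfonyl)ethene. Addition and β-elimination should give the (E)-2-(phenylsulfonyl)ethenyl lactone F5. Reductive desulfonylation (SmI2, DMPU, MeOH, THF, −78 °C) then leads directly to 17, so that 15 and 16 are bypassed.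

Step 18. Under the silyl triflate the primary silyl ether may be lost, the allylic C3–O bond may ionise, or the ester cleavage may stay incomplete, giving mixtures. The fallback splits the operation into two orthogonal cleavages and sets out from 32. Me2BBr (CH2Cl2, −78 °C, then aq. NaHCO3) cleaves acetals much faster than tert-butyl esters and should give the C3 alcohol tert-butyl ester F6. Aqueous H3PO4 (85 %) in toluene at rt then removes the tert-butyl group while silyl ethers are tolerated, and the route is rejoined at 34.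

Further compounds
F1 | step 6 | tert-butyl (2E)-4-[(4-methoxybenzyl)oxy]but-2-enoate | COc1ccc(COC/C=C/C(=O)OC(C)(C)C)cc1
F2 | step 6 | tert-butyl (3Z)-4-[(4-methoxybenzyl)oxy]but-3-enoate | COc1ccc(CO/C=C\CC(=O)OC(C)(C)C)cc1
F3 | step 6 | allyl 6-endo-(2-tert-butoxy-2-oxoethyl)-5-endo-(4-methoxybenzyloxy)-8-methyl-3-oxo-2-oxabicyclo[2.2.2]oct-7-ene-4-carboxylate | CC1=C[C@@H]2OC(=O)[C@@]1(C(=O)OCC=C)[C@H](OCc3ccc(OC)cc3)[C@@H]2CC(=O)OC(C)(C)C
F4 | step 6 | allyl 6-endo-(2-tert-butoxy-2-oxoethyl)-5-endo-hydroxy-8-methyl-3-oxo-2-oxabicyclo[2.2.2]oct-7-ene-4-carboxylate | CC1=C[C@@H]2OC(=O)[C@@]1(C(=O)OCC=C)[C@H](O)[C@@H]2CC(=O)OC(C)(C)C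
F5 | step 9 | tert-butyl 2-{5-(tert-butyldimethylsilyloxy)-8-methyl-3-oxo-8-[(E)-2-(phenylsulfonyl)ethenyl]-2-oxabicyclo[2.2.2]octan-6-yl}acetate | C[C@@]1(/C=C/S(=O)(=O)c3ccccc3)C[C@@H]2OC(=O)[C@H]1[C@H](O[Si](C)(C)C(C)(C)C)[C@@H]2CC(=O)OC(C)(C)C
F6 | step 18 | tert-butyl ester of 34 (free C3–OH; silyl ethers at O6, O3′ and O4′) | C=C[C@]1(C)C[C@H](OC(=O)C(=C)[C@@H](O[Si](C)(C)C(C)(C)C)CO[Si](C)(C)C(C)(C)C)[C@@H](C(=C)C(=O)OC(C)(C)C)[C@@H](O[Si](C)(C)C(C)(C)C)[C@@H]1C(=C)CO
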